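**Retrosynthetic overview**

1. Numbering: the carbocycle is numbered as tricyclo[5.4.0.0^2,8]undecane (C1–C11) and these locants are kept for the same carbons in every intermediate; C12 is the acetoxymethyl carbon. Feature used: in the cyclobutane C1–C2–C8–C7, C8 carries only C9 outside the four-membered ring, so the C7–C8 bond can come from a cyclopentanone C2–C8–C9(=O)–C7–C1 whose carbonyl carbon C9 is pushed out of the ring.
2. Target ⇒ (primary acetate, C5 angelate, C9 methyl by cuprate) enone 29 ⇒ aldol condensation C10→C9 on keto aldehyde 27 closes the cyclohexenone C1–C11–C10–C9–C8.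
3. 27 ⇒ ester 24 ⇒ photochemical Wolff contraction of diazoketone 21 (bicyclo[4.2.1]nonan-8-one → bicyclo[4.1.1]octane), which forms C7–C8 and the cyclobutane.
4. 21 ⇒ SmI2 ketyl–enone closure C3→C2 of keto aldehyde 17 (seven-membered ring, C2 and C3) ⇒ lactone aldol (C6, C5), α′-alkylation (C7) and anti cuprate addition (C1) starting from (R)-4-silyloxycyclopentenone 1.
5. Ring order: cyclopentane (bought) → cycloheptane (step 13) → cyclobutane (step 16) → cyclohexanone (step 19).

Key step: step 16

Assumption (chemistry): the C1 arm is carried as an isopropenyl group, a masked acetyl that needs no acid to install or unmask, in place of a ketal, which changes only a spectator group of the key-step precursor and product; enone 1 and aldehyde 11 are taken as purchasable.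

**Route**

Step 1
Reactants: 1 (R)-4-(tert-butyldimethylsilyloxy)cyclopent-2-en-1-one
Product: 3 (R)-4-(prop-1-en-2-yl)cyclopent-2-en-1-one, via β-silyloxy ketone 2 (not isolated)
Conditions: CH2=C(CH3)MgBr, CuBr·SMe2 (cat.), THF, −78 °C; aq NH4Cl; then DBU, CH2Cl2, 0 °C
Reagents that add atoms: isopropenylmagnesium bromide, C=C(C)[Mg]Br
Why: Copper-catalysed conjugate addition occurs anti to the neighbouring silyloxy group (sets C1, R), and base then expels silanol by E1cB elimination to give the 4-substituted cyclopentenone.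

Step 2
Reactants: 3 (R)-4-(prop-1-en-2-yl)cyclopent-2-en-1-one
Product: 4 trans-3-methyl-4-(prop-1-en-2-yl)-1-(trimethylsilyloxy)cyclopent-1-ene
Conditions: Me2CuLi (from MeLi, CuI), Et2O, −78 °C; then Me3SiCl, Et3N, −78 → 0 °C
Reagents that add atoms: methyllithium, [Li]C; chlorotrimethylsilane, C[Si](C)(C)Cl
Why: Gilman cuprate 1,4-addition (anti to the isopropenyl group) with in situ silylation gives the enol ether regiospecifically toward C8; the new C2 centre is removed again in step 3.

Step 3
Reactants: 4 trans-3-methyl-4-(prop-1-en-2-yl)-1-(trimethylsilyloxy)cyclopent-1-ene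
Product: 5 (S)-3-methyl-4-(prop-1-en-2-yl)cyclopent-2-en-1-one
Conditions: Pd(OAc)2 (1 equiv), MeCN, rt
Reagents that add atoms: none
Why: Saegusa–Ito oxidation: palladation of the silyl enol ether at C8 and β-hydride elimination of the C2 hydrogen give the 3-methyl enone without touching C1.

Step 4
Reactants: 5 (S)-3-methyl-4-(prop-1-en-2-yl)cyclopent-2-en-1-one; 6 methyl bromoacetate
Product: 7 methyl 2-[trans-4-methyl-2-oxo-5-(prop-1-en-2-yl)cyclopent-3-en-1-yl]acetate
Conditions: LiN(i-Pr)2, THF, −78 °C; then 6, DMPU, −78 → −30 °C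
Reagents that add atoms: none
Why: Kinetic deprotonation gives the cross-conjugated α′ (C7) lithium enolate, which is alkylated anti to the adjacent isopropenyl group, setting C7 trans to C1.

Step 5
Reactants: 7 methyl 2-[trans-4-methyl-2-oxo-5-(prop-1-en-2-yl)cyclopent-3-en-1-yl]acetate
Product: 9 cis-fused lactone 5-methyl-4-(prop-1-en-2-yl)-3,3a,4,6a-tetrahydro-2H-cyclopenta[b]furan-2-one, via lithium alkoxide 8 (not isolated)
Conditions: LiBH(s-Bu)3, THF, −78 °C → rt; aq NH4Cl
Reagents that add atoms: none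
Why: The bulky hydride adds 1,2 to the β,β-disubstituted enone from the face opposite the adjacent C7 side chain, so the C9 alkoxide is cis to the ester arm and lactonises in situ to the cis-fused γ-lactone (reduction–lactonisation).

Step 6
Reactants: 9 cis-fused lactone 5-methyl-4-(prop-1-en-2-yl)-3,3a,4,6a-tetrahydro-2H-cyclopenta[b]furan-2-one
Product: 10 3-exo-methyl lactone 3,5-dimethyl-4-(prop-1-en-2-yl)-3,3a,4,6a-tetrahydro-2H-cyclopenta[b]furan-2-one
Conditions: LiN(i-Pr)2, THF, −78 °C; MeI, −78 → −40 °C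
Reagents that add atoms: iodomethane, CI
Why: Lactone enolate alkylation from the convex face; the configuration at C6 is provisional because the centre is enolised again in step 7.

Step 7
Reactants: 10 3-exo-methyl lactone; 11 3-[(4-methoxyphenyl)methoxy]propanal
Product: 12 aldol adduct 3-{(1R)-1-hydroxy-3-[(4-methoxyphenyl)methoxy]propyl}-3,5-dimethyl-4-(prop-1-en-2-yl)-3,3a,4,6a-tetrahydro-2H-cyclopenta[b]furan-2-one (hydroxyalkyl branch exo)
Conditions: LiN(i-Pr)2, THF, −78 °C; then 11, −78 °C; aq NH4Cl at −78 °C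
Reagents that add atoms: none
Why: Aldol addition of the fully substituted lactone lithium enolate: the aldehyde enters on the convex face (C5 branch exo and methyl endo, fixing C6) and a Zimmerman–Traxler chair with the aldehyde chain equatorial should put the C5 hydroxyl anti to ring carbon C7 (C5 R).

Step 8
Reactants: 12 aldol adduct
Product: 13 p-methoxybenzylidene acetal lactone (2,4-cis-1,3-dioxane spanning the C5 and C3 oxygens)
Conditions: DDQ, 4 Å molecular sieves, CH2Cl2, 0 °C
Reagents that add atoms: none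
Why: Anhydrous DDQ oxidises the PMB ether to an oxocarbenium ion that the 1,3-related C5 hydroxyl traps (DDQ oxidative acetalisation), protecting C5–OH without base and so without retro-aldol; the acetal carbon takes the aryl-equatorial configuration.

Step 9
Reactants: 13 p-methoxybenzylidene acetal lactone
Product: 14 diol (primary C12–OH and allylic C9–OH; acetal intact)
Conditions: LiAlH4, THF, 0 °C
Reagents that add atoms: none
Why: Hydride reduction of the lactone gives the primary and the allylic alcohol; the acetal and both alkenes are inert.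

Step 10
Reactants: 14 diol
Product: 15 C12 tert-butyldimethylsilyl ether with free C9–OH
Conditions: TBSCl, imidazole, CH2Cl2, 0 °C
Reagents that add atoms: tert-butyldimethylsilyl chloride, CC(C)(C)[Si](C)(C)Cl
Why: Silylation with the chloride and imidazole is selective for the primary C12 hydroxyl over the secondary allylic C9 hydroxyl.

Step 11
Reactants: 15 C12 silyl ether
Product: 16 diol with C5–OPMB (free primary C3–OH and allylic C9–OH)
Conditions: i-Bu2AlH (excess), CH2Cl2, −78 → 0 °C
Reagents that add atoms: none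
Why: Regioselective reductive opening of the p-methoxybenzylidene acetal: aluminium binds the less hindered primary oxygen, so hydride delivery leaves the PMB ether on the hindered C5 oxygen and frees C3–OH.

Step 12
Reactants: 16 diol with C5–OPMB
Product: 17 keto aldehyde (C3 aldehyde tethered through C4–C5–C6 to C7 of the 3-methylcyclopent-2-enone; isopropenyl on C1 trans to the chain)
Conditions: Dess–Martin periodinane, CH2Cl2, 0 °C → rt
Reagents that add atoms: none
Why: Dess–Martin oxidation converts the primary C3 alcohol into the aldehyde and the allylic C9 alcohol into the enone in one operation under non-basic conditions that spare the β-alkoxy aldehyde.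

Step 13
Reactants: 17 keto aldehyde
Product: 18 bicyclo[4.2.1]nonan-8-one hydroxy ketone (C3–OH, C5–OPMB, C6 methyl and CH2OTBS, C2 methyl, C1 isopropenyl anti to the C3–C6 bridge)
Conditions: SmI2, HMPA, t-BuOH, THF, high dilution, −78 → 0 °C
Reagents that add atoms: none
Why: SmI2 ketyl–olefin (ketyl–enone) reductive cyclisation: the C3 ketyl adds 7-exo-trig to C2, the β-carbon of the enone; the tether from C7 forces attack on the face cis to C6 (sets C2), and the ketyl oxygen is expected anti to the enone α-carbon C8 in the non-chelated HMPA transition state (sets C3, R).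

Step 14
Reactants: 18 hydroxy ketone
Product: 19 bis-silyl ketone (C3–OTBS)
Conditions: TBSOTf, 2,6-lutidine, CH2Cl2, −78 → 0 °C
Reagents that add atoms: tert-butyldimethylsilyl trifluoromethanesulfonate, CC(C)(C)[Si](C)(C)OS(=O)(=O)C(F)(F)F
Why: The silyl triflate with a hindered base silylates the neopentyl-type secondary C3 hydroxyl.

Step 15
Reactants: 19 bis-silyl ketone
Product: 21 α-diazoketone (diazo on C8, carbonyl C9 between C8 and C7), via trifluoroacetyl ketone 20 (not isolated)
Conditions: LiN(SiMe3)2, THF, −78 °C; CF3CO2CH2CF3; 1 M HCl work-up; then MsN3, Et3N, H2O, MeCN, rt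
Reagents that add atoms: methanesulfonyl azide, CS(=O)(=O)N=[N+]=[N-]; 2,2,2-trifluoroethyl trifluoroacetate, FC(F)(F)COC(=O)C(F)(F)F (its acyl group is held only in 20)
Why: Detrifluoroacetylative (Regitz-type deacylative) diazo transfer: C8 is the only enolisable α-carbon because C7 is a bridgehead, the trifluoroacetyl group activates C8, and the sulfonyl azide delivers N2 with loss of the acyl group.

Step 16
Reactants: 21 α-diazoketone; 22 methanol
Product: 24 bicyclo[4.1.1]octane methyl ester (CO2Me on C8, anti to the C3–C6 bridge), via ketene 23 (not isolated)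
Conditions: hν (medium-pressure Hg lamp, Pyrex, λ > 300 nm), degassed MeOH, 0 °C → rt
Reagents that add atoms: none
Why: Photolysis expels N2 from the ring-locked s-cis α-diazoketone and the C9–C7 bond migrates to C8, giving ketene 23, to which methanol adds; this is the classical photochemical Wolff ring contraction of cyclic 2-diazoketones, as in the contraction of diazocamphor-type bridged cyclopentanones to bicyclo[2.1.1]hexane esters. The cyclobutane C1–C2–C8–C7 is closed not by an end-to-end cyclisation but by a 1,2-shift inside the five-membered ring C2–C8–C9–C7–C1, with C9 extruded to the exocyclic ester carbon, and loss of N2 pays for the strain of the bicyclo[4.1.1]octane. C7 migrates with retention, so its configuration (set in step 4) and those of C1, C2, C3, C5 and C6 are untouched. The one new centre, C8, is set when the ester enol formed from 23 is protonated; the isomer drawn is the less crowded one, and its C8 epimer is equally usable because C8 is equilibrated through the aldehyde enolate in step 19. The selectivity needed is that C7 and nothing else migrates and that the diazo group sits on C8: C7 is the only other carbon on the carbonyl, and C8 was the only enolisable α-position in step 15. Carbene O–H insertion into methanol and a 1,2-shift from C2 are the side paths, both disfavoured for a diazoketone held s-cis in a ring.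

Step 17
Reactants: 24 methyl ester
Product: 25 C9 aldehyde
Conditions: i-Bu2AlH (1.2 equiv), CH2Cl2, −78 °C; MeOH quench
Reagents that add atoms: none
Why: Partial reduction of the methyl ester: the tetrahedral aluminium hemiacetal is stable at −78 °C and gives the aldehyde on work-up.

Step 18
Reactants: 25 C9 aldehyde
Product: 27 keto aldehyde (C11 methyl ketone on C1, C9 aldehyde on C8), via diol 26 (not isolated)
Conditions: OsO4 (cat.), NaIO4, 2,6-lutidine, 1,4-dioxane–H2O, rt
Reagents that add atoms: sodium periodate (oxygen passed on through OsO4), [Na+].[O-]I(=O)(=O)=O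
Why: Lemieux–Johnson cleavage: catalytic dihydroxylation of the only alkene and periodate cleavage of the diol unmask the C11 methyl ketone.

Step 19
Reactants: 27 keto aldehyde
Product: 29 tricyclic enone (C9=C10 conjugated to C11=O), via aldol 28 (not isolated)
Conditions: KOH (cat.), MeOH, 0 °C → rt
Reagents that add atoms: none
Why: Intramolecular aldol condensation: the methyl-ketone enolate (C10) adds to the C9 aldehyde (6-(enolexo)-exo-trig) and E1cB dehydration gives the bicyclo[3.1.1]heptenone; only the C8 epimer with the aldehyde anti to the C3–C6 bridge can reach C10, and the other epimer equilibrates through its enolate.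

Step 20
Reactants: 29 tricyclic enone
Product: 30 tricyclic ketone with C9 methyl
Conditions: Me2CuLi (from MeLi, CuI), Et2O, −78 → −20 °C; aq NH4Cl
Reagents that add atoms: methyllithium, [Li]C
Why: Gilman cuprate conjugate addition: the reagent attacks C9 from the face flanked by the C7–H bridge, away from the C2 bridge whose methyl group covers the other face (as with verbenone-type enones), setting C9 (R).

Step 21
Reactants: 30 tricyclic ketone with C9 methyl
Product: 31 C5 alcohol
Conditions: DDQ, CH2Cl2–pH 7 buffer, 0 °C → rt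
Reagents that add atoms: none
Why: Oxidative cleavage of the PMB ether with DDQ in wet solvent frees C5–OH; the silyl ethers and the ketone are inert.

Step 22
Reactants: 31 C5 alcohol; 32 angelic acid
Product: 34 C5 angelate, via mixed anhydride 33 (not isolated)
Conditions: 32, 2,4,6-Cl3C6H2COCl, Et3N, toluene, rt; then 31, 80 °C
Reagents that add atoms: 2,4,6-trichlorobenzoyl chloride, O=C(Cl)c1c(Cl)cc(Cl)cc1Cl (its acyl group is held only in 33)
Why: Yamaguchi-type esterification through the mixed anhydride, run without a nucleophilic catalyst so that the Z (angelate) double bond is not isomerised to the tiglate.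

Step 23
Reactants: 34 C5 angelate
Product: 35 diol (C3–OH and C12–OH free)
Conditions: HF·pyridine, pyridine, THF, 0 °C → rt
Reagents that add atoms: none
Why: Fluoride cleavage of both silyl ethers under mildly acidic conditions, which avoid acyl migration of the angelate.

Step 24
Reactants: 35 diol
Product: 36 CNP0212099.1
Conditions: Ac2O, pyridine, CH2Cl2, 0 °C
Reagents that add atoms: acetic anhydride, CC(=O)OC(C)=O
Why: Acylation selective for the primary C12 hydroxyl; the C3 hydroxyl next to quaternary C2 in the bridged ring reacts far more slowly.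

**Compound list**

1 | (R)-4-(tert-butyldimethylsilyloxy)cyclopent-2-en-1-one | O=C1C=C[C@H](O[Si](C)(C)C(C)(C)C)C1 | starting material
2 | trans-4-(tert-butyldimethylsilyloxy)-3-(prop-1-en-2-yl)cyclopentan-1-one | O=C1C[C@@H](C(C)=C)[C@H](O[Si](C)(C)C(C)(C)C)C1 | intermediate
3 | (R)-4-(prop-1-en-2-yl)cyclopent-2-en-1-one | O=C1C[C@@H](C(C)=C)C=C1 | intermediate
4 | trans-3-methyl-4-(prop-1-en-2-yl)-1-(trimethylsilyloxy)cyclopent-1-ene | C[Si](C)(C)OC1=C[C@@H](C)[C@H](C(C)=C)C1 | intermediate
5 | (S)-3-methyl-4-(prop-1-en-2-yl)cyclopent-2-en-1-one | O=C1C[C@@H](C(C)=C)C(C)=C1 | intermediate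
6 | methyl bromoacetate | COC(=O)CBr | starting material
7 | methyl 2-[trans-4-methyl-2-oxo-5-(prop-1-en-2-yl)cyclopent-3-en-1-yl]acetate | COC(=O)C[C@H]1C(=O)C=C(C)[C@@H]1C(C)=C | intermediate
8 | lithium alkoxide of methyl 2-[2-hydroxy-4-methyl-5-(prop-1-en-2-yl)cyclopent-3-en-1-yl]acetate (O cis to the acetate arm) | [Li+].COC(=O)C[C@H]1[C@@H]([O-])C=C(C)[C@@H]1C(C)=C | intermediate
9 | cis-fused 5-methyl-4-(prop-1-en-2-yl)-3,3a,4,6a-tetrahydro-2H-cyclopenta[b]furan-2-one (isopropenyl trans to the lactone ring) | O=C1C[C@@H]2[C@@H](C(C)=C)C(C)=C[C@@H]2O1 | intermediate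
10 | 3-exo-methyl lactone: 3,5-dimethyl-4-(prop-1-en-2-yl)-3,3a,4,6a-tetrahydro-2H-cyclopenta[b]furan-2-one | O=C1[C@@H](C)[C@@H]2[C@@H](C(C)=C)C(C)=C[C@@H]2O1 | intermediate
11 | 3-[(4-methoxyphenyl)methoxy]propanal | O=CCCOCc1ccc(OC)cc1 | starting material
12 | aldol adduct: 3-{(1R)-1-hydroxy-3-[(4-methoxyphenyl)methoxy]propyl}-3,5-dimethyl-4-(prop-1-en-2-yl)-3,3a,4,6a-tetrahydro-2H-cyclopenta[b]furan-2-one (C5 branch exo, 3-methyl endo) | O=C1[C@@](C)([C@H](O)CCOCc3ccc(OC)cc3)[C@@H]2[C@@H](C(C)=C)C(C)=C[C@@H]2O1 | intermediate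
13 | acetal lactone: 3-[cis-2-(4-methoxyphenyl)-1,3-dioxan-4-yl]-3,5-dimethyl-4-(prop-1-en-2-yl)-3,3a,4,6a-tetrahydro-2H-cyclopenta[b]furan-2-one | O=C1[C@@](C)([C@H]3CCO[C@@H](c4ccc(OC)cc4)O3)[C@@H]2[C@@H](C(C)=C)C(C)=C[C@@H]2O1 | intermediate
14 | diol from lactone reduction: C12 primary alcohol and cis C9 allylic alcohol on the 3-methyl-4-isopropenylcyclopent-2-ene, acetal retained | OC[C@@](C)([C@H]3CCO[C@@H](c4ccc(OC)cc4)O3)[C@@H]1[C@@H](C(C)=C)C(C)=C[C@@H]1O | intermediate
15 | C12 tert-butyldimethylsilyl ether of 14 | CC(C)(C)[Si](C)(C)OC[C@@](C)([C@H]3CCO[C@@H](c4ccc(OC)cc4)O3)[C@@H]1[C@@H](C(C)=C)C(C)=C[C@@H]1O | intermediate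
16 | C5 PMB ether diol (free C3–OH and C9–OH, C12–OTBS) | CC(C)(C)[Si](C)(C)OC[C@@](C)([C@H](OCc2ccc(OC)cc2)CCO)[C@@H]1[C@@H](C(C)=C)C(C)=C[C@@H]1O | intermediate
17 | keto aldehyde: (3R)-3-[(4-methoxyphenyl)methoxy]-4-methyl-4-(tert-butyldimethylsilyloxymethyl)-4-[trans-4-methyl-2-oxo-5-(prop-1-en-2-yl)cyclopent-3-en-1-yl]butanal | O=CC[C@@H](OCc2ccc(OC)cc2)[C@](C)(CO[Si](C)(C)C(C)(C)C)[C@H]1C(=O)C=C(C)[C@@H]1C(C)=C | intermediate
18 | bicyclo[4.2.1]nonan-8-one with C3–OH, C5–OPMB, C6 methyl and CH2OTBS, C2 methyl, C1 isopropenyl anti to the C3–C6 bridge | COc1ccc(cc1)CO[C@@H]2C[C@@H](O)[C@]3(C)CC(=O)[C@@H]([C@H]3C(C)=C)[C@@]2(C)CO[Si](C)(C)C(C)(C)C | intermediate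
19 | C3 tert-butyldimethylsilyl ether of 18 | COc1ccc(cc1)CO[C@@H]2C[C@@H](O[Si](C)(C)C(C)(C)C)[C@]3(C)CC(=O)[C@@H]([C@H]3C(C)=C)[C@@]2(C)CO[Si](C)(C)C(C)(C)C | intermediate
20 | C8 trifluoroacetyl derivative of 19 (C8 configuration open, enolised) | COc1ccc(cc1)CO[C@@H]2C[C@@H](O[Si](C)(C)C(C)(C)C)[C@]3(C)C(C(=O)C(F)(F)F)C(=O)[C@@H]([C@H]3C(C)=C)[C@@]2(C)CO[Si](C)(C)C(C)(C)C | intermediate
21 | bridged α-diazoketone: 7-diazobicyclo[4.2.1]nonan-8-one (diazo on C8) with the substituents of 19 | COc1ccc(cc1)CO[C@@H]2C[C@@H](O[Si](C)(C)C(C)(C)C)[C@]3(C)C(=[N+]=[N-])C(=O)[C@@H]([C@H]3C(C)=C)[C@@]2(C)CO[Si](C)(C)C(C)(C)C | intermediate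
22 | methanol | CO | starting material
23 | ketene on C8 of the bicyclo[4.1.1]octane | COc1ccc(cc1)CO[C@@H]2C[C@@H](O[Si](C)(C)C(C)(C)C)[C@]3(C)C(=C=O)[C@@H]([C@H]3C(C)=C)[C@@]2(C)CO[Si](C)(C)C(C)(C)C | intermediate
24 | methyl bicyclo[4.1.1]octane-7-carboxylate (ester on C8 anti to the C3–C6 bridge; C1 isopropenyl, C2 methyl, C3–OTBS, C5–OPMB, C6 methyl and CH2OTBS) | COc1ccc(cc1)CO[C@@H]2C[C@@H](O[Si](C)(C)C(C)(C)C)[C@]3(C)[C@@H](C(=O)OC)[C@@H]([C@H]3C(C)=C)[C@@]2(C)CO[Si](C)(C)C(C)(C)C | intermediate
25 | C9 aldehyde corresponding to 24 | COc1ccc(cc1)CO[C@@H]2C[C@@H](O[Si](C)(C)C(C)(C)C)[C@]3(C)[C@@H](C=O)[C@@H]([C@H]3C(C)=C)[C@@]2(C)CO[Si](C)(C)C(C)(C)C | intermediate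
26 | 1,2-diol from dihydroxylation of the isopropenyl group of 25 (new carbinol centre open) | COc1ccc(cc1)CO[C@@H]2C[C@@H](O[Si](C)(C)C(C)(C)C)[C@]3(C)[C@@H](C=O)[C@@H]([C@H]3C(C)(O)CO)[C@@]2(C)CO[Si](C)(C)C(C)(C)C | intermediate
27 | keto aldehyde: C1 acetyl and C8 formyl, both anti to the C3–C6 bridge | COc1ccc(cc1)CO[C@@H]2C[C@@H](O[Si](C)(C)C(C)(C)C)[C@]3(C)[C@@H](C=O)[C@@H]([C@H]3C(C)=O)[C@@]2(C)CO[Si](C)(C)C(C)(C)C | intermediate
28 | β-hydroxy ketone (C9–OH, configuration open) of the tricyclo[5.4.0.0^2,8]undecan-11-one | COc1ccc(cc1)CO[C@@H]2C[C@@H](O[Si](C)(C)C(C)(C)C)[C@]3(C)[C@@H]4[C@@H]([C@H]3C(=O)CC4O)[C@@]2(C)CO[Si](C)(C)C(C)(C)C | intermediate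
29 | tricyclo[5.4.0.0^2,8]undec-9-en-11-one (C3–OTBS, C5–OPMB, C6 methyl and CH2OTBS, C2 methyl) | COc1ccc(cc1)CO[C@@H]2C[C@@H](O[Si](C)(C)C(C)(C)C)[C@]3(C)[C@@H]4[C@@H]([C@H]3C(=O)C=C4)[C@@]2(C)CO[Si](C)(C)C(C)(C)C | intermediate
30 | (9R)-9-methyl ketone from 29 | COc1ccc(cc1)CO[C@@H]2C[C@@H](O[Si](C)(C)C(C)(C)C)[C@]3(C)[C@@H]4[C@@H]([C@H]3C(=O)C[C@H]4C)[C@@]2(C)CO[Si](C)(C)C(C)(C)C | intermediate
31 | C5 alcohol (C3–OTBS, C12–OTBS) | O[C@@H]1C[C@@H](O[Si](C)(C)C(C)(C)C)[C@]2(C)[C@@H]3[C@@H]([C@H]2C(=O)C[C@H]3C)[C@@]1(C)CO[Si](C)(C)C(C)(C)C | intermediate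
32 | angelic acid, (Z)-2-methylbut-2-enoic acid | C/C=C(/C)C(=O)O | starting material
33 | angelic 2,4,6-trichlorobenzoic mixed anhydride | C/C=C(/C)C(=O)OC(=O)c1c(Cl)cc(Cl)cc1Cl | intermediate
34 | C5 angelate (C3–OTBS, C12–OTBS) | C/C=C(/C)C(=O)O[C@@H]1C[C@@H](O[Si](C)(C)C(C)(C)C)[C@]2(C)[C@@H]3[C@@H]([C@H]2C(=O)C[C@H]3C)[C@@]1(C)CO[Si](C)(C)C(C)(C)C | intermediate
35 | C5 angelate diol (C3–OH, C12–OH) | C/C=C(/C)C(=O)O[C@@H]1C[C@@H](O)[C@]2(C)[C@@H]3[C@@H]([C@H]2C(=O)C[C@H]3C)[C@@]1(C)CO | intermediate
36 | CNP0212099.1: 6-(acetoxymethyl)-3-hydroxy-2,6,9-trimethyl-11-oxotricyclo[5.4.0.0^2,8]undecan-5-yl (Z)-2-methylbut-2-enoate, configuration as in the SMILES | C/C=C(/C)C(=O)O[C@@H]1C[C@@H](O)[C@]2(C)[C@@H]3[C@@H]([C@H]2C(=O)C[C@H]3C)[C@@]1(C)COC(C)=O | target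

**Step count and risks**

Total step count: 24. Longest linear sequence: 24 steps (from 1; compounds 6, 11, 22 and 32 are bought).

Steps most likely to fail:

1. Step 16 (Wolff contraction). The carbene may be captured by methanol (O–H insertion) or insert into a C–H bond before C7 migrates, or migration may be slowed by the strain of the bicyclo[4.1.1]octane. Fallback, from ketone 19 back to ester 24: the lithium enolate of 19 (LiN(SiMe3)2, THF, −78 °C) is brominated at C8 with N-bromosuccinimide to give α-bromo ketone F1. NaOMe in MeOH then adds to C9, and the C9–C7 bond shifts to C8 with loss of bromide. This semibenzilic (quasi-Favorskii) contraction is the ionic counterpart of the same 1,2-shift and is open here because bridgehead C7 cannot enolise; methoxide equilibrates C8 and delivers 24.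

2. Step 13 (SmI2 closure of the seven-membered ring). The aldehyde may be over-reduced, the enone may be reduced before ring closure, or the ketyl may couple at the C9 carbonyl (pinacol-type six-membered closure) instead of adding to C2. Fallback, from keto aldehyde 17 back to alcohol 18: PhSeSiMe3 (cat. ZnI2) adds across the aldehyde to give O-silyl hemiselenoacetal F2. Bu3SnH and AIBN under slow addition in benzene at 80 °C then generate the neutral α-silyloxy radical at C3, which closes onto C2 in a tin-hydride chain (Giese-type 7-exo cyclisation) with no reductant present that can attack either carbonyl, giving trimethylsilyl ether F3. K2CO3 in MeOH removes the trimethylsilyl group to give 18.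

3. Step 7 (lactone aldol). Facial discrimination at the aldehyde carbon (C5) may be poor, or the lithium aldolate may undergo retro-aldol. Fallback, from lactone 10 back to 12: the aldol is run without regard to C5 (C6 is still fixed by exo attack) and the mixture of 12 and its C5 epimer F4 is oxidised with Dess–Martin periodinane to β-keto lactone F5. F5 is reduced under reagent control with (S)-1-methyl-3,3-diphenyltetrahydro-1H,3H-pyrrolo[1,2-c][1,3,2]oxazaborole (cat.) and catecholborane (CBS reduction), with quaternary C6 as the large group, to give 12 with C5 (R).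

Further compounds
F1 | step 16 | C8 α-bromo ketone of 19 (C8 configuration open) | COc1ccc(cc1)CO[C@@H]2C[C@@H](O[Si](C)(C)C(C)(C)C)[C@]3(C)C(Br)C(=O)[C@@H]([C@H]3C(C)=C)[C@@]2(C)CO[Si](C)(C)C(C)(C)C
F2 | step 13 | O-trimethylsilyl hemiselenoacetal of 17 at C3 (C3 configuration open) | C[Si](C)(C)OC([Se]c3ccccc3)C[C@@H](OCc2ccc(OC)cc2)[C@](C)(CO[Si](C)(C)C(C)(C)C)[C@H]1C(=O)C=C(C)[C@@H]1C(C)=C
F3 | step 13 | C3 trimethylsilyl ether of 18 | COc1ccc(cc1)CO[C@@H]2C[C@@H](O[Si](C)(C)C)[C@]3(C)CC(=O)[C@@H]([C@H]3C(C)=C)[C@@]2(C)CO[Si](C)(C)C(C)(C)C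
F4 | step 7 | C5 epimer of aldol adduct 12 | O=C1[C@@](C)([C@@H](O)CCOCc3ccc(OC)cc3)[C@@H]2[C@@H](C(C)=C)C(C)=C[C@@H]2O1
F5 | step 7 | β-keto lactone (C5 ketone) from 12 and F4 | O=C1[C@@](C)(C(=O)CCOCc3ccc(OC)cc3)[C@@H]2[C@@H](C(C)=C)C(C)=C[C@@H]2O1
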